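The route rests on forming the heterocycle of the top flavan unit last, by an oxygen 1,2-shift. O1, C2 and C3 of that ring carry the 2,3-cis oxygen pair beside the 4β-aryl bond; the same three atoms are present in a trans-3-aryl-2,3-dihydrobenzofuran in which the ether oxygen is bonded to the future C3 and the exocyclic carbinol carbon is the future C2. In one operation the key step moves the oxygen to C2, closes the pyran ring and inverts both carbons, giving the 2,3-cis-3,4-trans unit as its 3-acetate. The precursor is the benzylated epioritin-(4β→6)-epioritin-4α-ol dimer carrying this dihydrobenzofuran at C6, with a benzylic mesylate beside a triflate-deactivated aryl ring.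

Key step: step 22

Assumption: the sense of induction of (R)-t-BuPyOx (step 3) is taken as drawn; if it is opposite, the enantiomeric ligand is used with no other change.

Convention: α and β mean below and above the flavan heterocycle drawn with ring A on the left and O1 at the top; every flavan unit has its 2-aryl group α.

**Route**

Step 1
Reactants: 1 2,3,4-trihydroxyacetophenone (gallacetophenone)
Product: 2 3,4-bis(benzyloxy)-2-hydroxyacetophenone
Conditions: BnBr (2.1 equiv), K2CO3, acetone, reflux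
Reagents that add atoms: benzyl bromide, BrCc1ccccc1
Why: Williamson etherification; the 2-hydroxyl is hydrogen-bonded to the carbonyl and reacts last, so the 3- and 4-hydroxyls should be benzylated selectively.

Step 2
Reactants: 2 3,4-bis(benzyloxy)-2-hydroxyacetophenone
Product: 4 7,8-bis(benzyloxy)-4H-chromen-4-one, via enaminone 3 (not isolated)
Conditions: Me2NCH(OMe)2, toluene, 100 °C; then HCl (aq.), CH2Cl2, rt
Reagents that add atoms: N,N-dimethylformamide dimethyl acetal, COC(OC)N(C)C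
Why: enaminone formation followed by acid-promoted addition of the phenol and loss of dimethylamine is the standard chromone synthesis from 2-hydroxyacetophenones.

Step 3
Reactants: 4 7,8-bis(benzyloxy)-4H-chromen-4-one; 5 4-(benzyloxy)phenylboronic acid
Product: 6 (2S)-7,8-bis(benzyloxy)-2-[4-(benzyloxy)phenyl]chroman-4-one
Conditions: Pd(OCOCF3)2 (5 mol %), (R)-t-BuPyOx (6 mol %), NH4PF6, H2O, ClCH2CH2Cl, 60 °C
Reagents that add atoms: none
Why: palladium-catalysed asymmetric conjugate addition of an arylboronic acid to a chromone; the PyOx ligand selects the enone face and so sets C2, and benzyl ethers are inert.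

Step 4
Reactants: 6 (2S)-flavanone
Product: 7 (2S)-7,8-bis(benzyloxy)-2-[4-(benzyloxy)phenyl]-4-(tert-butyldimethylsilyloxy)-2H-chromene
Conditions: TBSOTf, Et3N, CH2Cl2, 0 °C
Reagents that add atoms: tert-butyldimethylsilyl triflate, CC(C)(C)[Si](C)(C)OS(=O)(=O)C(F)(F)F
Why: soft enolisation gives the silyl enol ether without a free enolate, so ring opening by β-elimination of the phenoxide, which would racemise C2, is avoided.

Step 5
Reactants: 7 silyl enol ether
Product: 9 7,8-bis(benzyloxy)-2α-[4-(benzyloxy)phenyl]-4α-(tert-butyldimethylsilyloxy)chroman-3β-ol, via alkylborane 8 (not isolated)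
Conditions: BH3·THF, THF, 0 °C to rt; then H2O2, NaHCO3 (aq.), 0 °C
Reagents that add atoms: borane–tetrahydrofuran, [BH3].C1CCOC1 (boron of 8); hydrogen peroxide, OO (hydroxyl oxygen of 9)
Why: hydroboration–oxidation of a silyl enol ether; borane adds syn across C3=C4 from the face opposite the 2-aryl group with boron on C3, so oxidation with retention should give the 3β-alcohol and leave the silyl ether on the α face of C4 (4-protected 2,3-trans-3,4-trans diol).

Step 6
Reactants: 9 3β-alcohol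
Product: 10 (2R,4R)-7,8-bis(benzyloxy)-2-[4-(benzyloxy)phenyl]-4-(tert-butyldimethylsilyloxy)chroman-3-one
Conditions: Dess–Martin periodinane, CH2Cl2, rt
Reagents that add atoms: none
Why: Dess–Martin oxidation under near-neutral conditions should spare the benzylic silyl ether and the two enolisable α-centres.

Step 7
Reactants: 10 flavan-3-one
Product: 11 7,8-bis(benzyloxy)-2α-[4-(benzyloxy)phenyl]-4α-(tert-butyldimethylsilyloxy)chroman-3α-ol (all-cis)
Conditions: LiBH(s-Bu)3, THF, −78 °C; then NH4Cl (aq.)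
Reagents that add atoms: none
Why: the bulky hydride attacks the face opposite the cis 2-aryl and 4-silyloxy groups and gives the axial 3α-alcohol, the established outcome for flavan-3-ones, which sets the 2,3-cis-3,4-cis triad.

Step 8
Reactants: 11 all-cis silyl ether
Product: 12 (2R,3R,4R)-7,8-bis(benzyloxy)-2-[4-(benzyloxy)phenyl]chroman-3,4-diol (tri-O-benzyl-epioritin-4α-ol)
Conditions: Bu4NF, AcOH, THF, 0 °C to rt
Reagents that add atoms: none
Why: buffered fluoride desilylation; a silyl shift between the cis oxygens in step 7 would be harmless because both isomers give 12.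

Step 9
Reactants: 12 diol
Product: 13 3,4-O-isopropylidene ketal of 12
Conditions: Me2C(OMe)2, PPTS (cat.), CH2Cl2, rt
Reagents that add atoms: 2,2-dimethoxypropane, COC(C)(C)OC
Why: ketal exchange with a cis-1,2-diol is fast under mild acid and gives the cis-fused dioxolane, the only fusion this ring can accept.

Step 10
Reactants: 12 diol
Product: 14 3,4-di-O-acetate of 12
Conditions: Ac2O, pyridine, DMAP (cat.), CH2Cl2, rt
Reagents that add atoms: acetic anhydride, CC(=O)OC(C)=O
Why: standard acylation turns O4 into a leaving group and O3 into a participating group for step 12.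

Step 11
Reactants: 14 diacetate
Product: 15 6-bromo derivative of 14
Conditions: NBS, MeCN, 0 °C, dark
Reagents that add atoms: N-bromosuccinimide, O=C1CCC(=O)N1Br
Why: electrophilic bromination goes to C6 (ortho to O7, para to O1), the most activated position; the bromine blocks self-condensation in step 12 and is the handle for step 16.

Step 12
Reactants: 13 ketal (2 equiv, excess recovered); 15 bromo diacetate
Product: 16 6-bromo-3-O-acetyl-tri-O-benzyl-epioritin-(4β→6)-tri-O-benzyl-epioritin-4α-ol 3,4-acetonide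
Conditions: BF3·OEt2, CH2Cl2, −78 to −40 °C
Reagents that add atoms: none
Why: Friedel–Crafts coupling of a flavan-4-yl acetate; the Lewis acid ionises the 4-acetate, the 3-acetoxy group shields the α face, and C6 of 13 attacks from the β face to set the 3,4-trans (4β) bond, which keeps the unproven ring expansion to a single step.

Step 13
Reactants: 16 dimer acetate
Product: 17 3-hydroxy dimer (upper unit 3α-OH)
Conditions: K2CO3 (cat.), MeOH–THF, rt
Reagents that add atoms: none
Why: transesterification removes the acetate, which would not survive the aryllithium of step 16.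

Step 14
Reactants: 17 3-hydroxy dimer
Product: 18 6-bromo-3-O-benzyl-tri-O-benzyl-epioritin-(4β→6)-tri-O-benzyl-epioritin-4α-ol 3,4-acetonide
Conditions: NaH, BnBr, Bu4NI (cat.), DMF, 0 °C to rt
Reagents that add atoms: benzyl bromide, BrCc1ccccc1
Why: Williamson benzylation of the secondary alcohol gives a protecting group that tolerates all later steps and leaves in the final hydrogenolysis.

Step 15
Reactants: 19 2,3,4-trihydroxybenzaldehyde
Product: 20 3,4-bis(benzyloxy)-2-hydroxybenzaldehyde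
Conditions: BnBr (2.1 equiv), K2CO3, DMF, rt
Reagents that add atoms: benzyl bromide, BrCc1ccccc1
Why: as in step 1, the chelated 2-hydroxyl is left free while the 3- and 4-hydroxyls are etherified.

Step 16
Reactants: 18 dimer bromide; 20 3,4-bis(benzyloxy)-2-hydroxybenzaldehyde (as its sodium phenoxide, pre-formed with NaH)
Product: 23 2-[(dimer-6-yl)(p-tolylsulfonyl)methyl]-5,6-bis(benzyloxy)phenol (both epimers at the sulfonyl carbon), via aryllithium 21 (not isolated), via benzhydrol 22 (not isolated)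
Conditions: n-BuLi, THF, −78 °C; then sodium phenoxide of 20, −78 to −20 °C; H2O; then p-TolSO2Na, AcOH, CH2Cl2, rt
Reagents that add atoms: sodium p-toluenesulfinate, Cc1ccc(cc1)S(=O)[O-].[Na+]
Why: bromine–lithium exchange and addition to the aldehyde give the ortho-hydroxybenzhydrol, whose doubly activated carbinol is ionised by weak acid and trapped at sulfur by sulfinate to give the base-labile quinone methide precursor.

Step 17
Reactants: 24 2-bromo-4'-hydroxyacetophenone
Product: 25 4-(bromoacetyl)phenyl trifluoromethanesulfonate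
Conditions: (CF3SO2)2O, 2,6-lutidine, CH2Cl2, −78 to 0 °C
Reagents that add atoms: trifluoromethanesulfonic anhydride, O=S(=O)(OS(=O)(=O)C(F)(F)F)C(F)(F)F
Why: O-sulfonylation of the phenol with a hindered base that does not alkylate on the phenacyl bromide; the triflate is chosen because it withdraws from the ring in both σ and π sense.

Step 18
Reactants: 25 phenacyl bromide; 26 quinine or quinidine
Product: 27 N-[2-oxo-2-(4-trifluoromethanesulfonyloxyphenyl)ethyl]quininium or -quinidinium bromide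
Conditions: THF, rt
Reagents that add atoms: none
Why: the quinuclidine nitrogen, far more nucleophilic than the quinoline nitrogen, is alkylated by the phenacyl bromide and the salt should precipitate.

Step 19
Reactants: 23 sulfone; 27 cinchona salt (pseudoenantiomer giving the 2S,3R ketone)
Product: 30 trans-(2S,3R)-6,7-bis(benzyloxy)-3-(dimer-6-yl)-2-[4-(trifluoromethanesulfonyloxy)benzoyl]-2,3-dihydrobenzofuran, via quinone methide 28 (not isolated), via ammonium ylide 29 (not isolated)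
Conditions: Cs2CO3, CH2Cl2, rt
Reagents that add atoms: none
Why: [4+1] annulation of an ammonium ylide with an ortho-quinone methide; conjugate addition and displacement of the alkaloid by the phenoxide close the five-membered ring, the trans isomer is favoured because betaine formation is reversible, and the cinchona leaving group selects the face of the methide carbon, which the remote stereocentres of the dimer cannot do.

Step 20
Reactants: 30 dihydrobenzofuranyl ketone
Product: 31 (S)-carbinol, (S)-[(2S,3R)-6,7-bis(benzyloxy)-3-(dimer-6-yl)-2,3-dihydrobenzofuran-2-yl][4-(trifluoromethanesulfonyloxy)phenyl]methanol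
Conditions: RuCl[(R,R)-TsDPEN](p-cymene) (3 mol %), HCO2H–Et3N (5:2), CH2Cl2, rt
Reagents that add atoms: none
Why: Noyori asymmetric transfer hydrogenation of the aryl ketone; the (R,R) catalyst should give the (S)-carbinol, the same sense as Felkin–Anh attack anti to the ring oxygen, so reagent and substrate control are matched.

Step 21
Reactants: 31 (S)-carbinol
Product: 32 (S)-mesylate of 31 (key-step precursor)
Conditions: (MeSO2)2O, Et3N, CH2Cl2, −20 °C; cold aqueous work-up, used without chromatography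
Reagents that add atoms: methanesulfonic anhydride, CS(=O)(=O)OS(C)(=O)=O
Why: sulfonylation at oxygen retains configuration, the anhydride avoids chloride displacement, and the triflate-bearing ring and the β-oxygen should make this benzylic mesylate stable enough to handle.

Step 22
Reactants: 32 (S)-mesylate
Product: 34 protected trimer, 3-O-acetyl-7,8-di-O-benzyl-4'-O-triflyl-epioritin-(4β→6)-tetra-O-benzyl-epioritin-(4β→6)-tri-O-benzyl-epioritin-4α-ol 3,4-acetonide, via bridged oxonium ion 33 (not isolated)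
Conditions: Zn(OAc)2 (anhydrous, 5 equiv), AcOH–1,4-dioxane (1:2), 55 °C
Reagents that add atoms: zinc diacetate, CC(=O)[O-].CC(=O)[O-].[Zn+2]
Why: Proposed new method: divalent zinc assists loss of the mesylate while the dihydrobenzofuran oxygen, antiperiplanar to it, attacks the carbinyl carbon from the rear to give the aryl-bridged oxiranium ion 33, and zinc-bound acetate then opens 33 at the ring-fusion carbon from the side opposite oxygen, so the oxygen moves from C3 to C2 and the five-membered ring becomes the pyran ring. The closest known reaction type is the zinc acetate-mediated ring expansion of tetrahydrofuran-2-yl carbinyl sulfonates to 3-acetoxytetrahydropyrans, with the aziridinium-based expansion of prolinols to 3-substituted piperidines as its nitrogen counterpart; neither has been shown with an aryl ether oxygen or a benzylic leaving group. The pyran ring is closed by a 3-exo-tet attack of oxygen on the side-chain carbon, and the six-membered ring appears when the old O–C bond is cut. C2 is set by stereospecific inversion of the (S)-mesylate carbon and C3 by stereospecific inversion of the former dihydrobenzofuran C2, while C4 is untouched, which converts the trans-dihydrobenzofuran into the 2α-aryl-3α-acetoxy-4β-aryl pattern. The step needs oxygen participation to beat benzylic ionisation and direct acetate displacement, and needs acetate to attack the fusion carbon and not the benzylic one; the triflyloxy group (a net acceptor, whereas an acyloxy group still donates to a benzylic cation) and the β-oxygen suppress the free cation and remove the benzylic bias, zinc keeps free acetate low, and attack at the fusion carbon releases the strain of both small rings. Acetate-buffered acetic acid should leave the benzyl ethers, the ketal, the triflate and the interflavan bond untouched.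

Step 23
Reactants: 34 protected trimer
Product: 35 trimer 3,4-diol (lower unit 3α,4α-diol free; top unit still 3-acetate and 4'-triflate)
Conditions: AcOH–H2O–THF (3:1:1), 40 °C
Reagents that add atoms: none
Why: acid-catalysed ketal hydrolysis, done while the top aryl ring is still deactivated; the 8-oxygen and the missing 5-oxygen make C4 ionisation slow, so the C4–O bond and both interflavan bonds should persist.

Step 24
Reactants: 35 trimer diol
Product: 36 nona-O-benzyl trimer (top unit 3-OH and 4'-OH free)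
Conditions: Et4NOH (aq.), 1,4-dioxane, rt; then NH4Cl (aq.)
Reagents that add atoms: none
Why: hydroxide saponifies the acetate and cleaves the aryl triflate at sulfur in one operation at room temperature, which limits base-induced opening at C2.

Step 25
Reactants: 36 nona-O-benzyl trimer
Product: 37 epioritin-(4β→6)-epioritin-(4β→6)-epioritin-4α-ol (target)
Conditions: H2 (1 atm), Pd(OH)2/C, THF–MeOH, rt
Reagents that add atoms: none
Why: hydrogenolysis of the nine benzyl ethers under neutral conditions; the secondary benzylic C4–OH and C2–O1 bonds of electron-rich flavans are cleaved far more slowly than O-benzyl groups.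

**Compound list**

1 | 2,3,4-trihydroxyacetophenone (gallacetophenone) | CC(=O)c1ccc(O)c(O)c1O | starting material
2 | 3,4-bis(benzyloxy)-2-hydroxyacetophenone | CC(=O)c1ccc(OCc2ccccc2)c(OCc2ccccc2)c1O | intermediate
3 | (E)-1-[3,4-bis(benzyloxy)-2-hydroxyphenyl]-3-(dimethylamino)prop-2-en-1-one (enaminone, not isolated) | CN(C)/C=C/C(=O)c1ccc(OCc2ccccc2)c(OCc2ccccc2)c1O | intermediate
4 | 7,8-bis(benzyloxy)-4H-chromen-4-one | O=c1ccoc2c(OCc3ccccc3)c(OCc3ccccc3)ccc12 | intermediate
5 | 4-(benzyloxy)phenylboronic acid | OB(O)c1ccc(OCc2ccccc2)cc1 | starting material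
6 | (2S)-7,8-bis(benzyloxy)-2-[4-(benzyloxy)phenyl]chroman-4-one | O=C1C[C@@H](c2ccc(OCc3ccccc3)cc2)Oc2c1ccc(OCc1ccccc1)c2OCc1ccccc1 | intermediate
7 | (2S)-7,8-bis(benzyloxy)-2-[4-(benzyloxy)phenyl]-4-(tert-butyldimethylsilyloxy)-2H-chromene | CC(C)(C)[Si](C)(C)OC1=C[C@@H](c2ccc(OCc3ccccc3)cc2)Oc2c1ccc(OCc1ccccc1)c2OCc1ccccc1 | intermediate
8 | alkylborane from 7 (2α-aryl, 3β-boryl, 4α-silyloxy; not isolated) | c1cc2c(c(OCc5ccccc5)c1OCc5ccccc5)O[C@H](c1ccc(OCc5ccccc5)cc1)[C@@H](B)[C@@H]2O[Si](C)(C)C(C)(C)C | intermediate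
9 | 7,8-bis(benzyloxy)-2α-[4-(benzyloxy)phenyl]-4α-(tert-butyldimethylsilyloxy)chroman-3β-ol (2,3-trans-3,4-trans) | c1cc2c(c(OCc5ccccc5)c1OCc5ccccc5)O[C@H](c1ccc(OCc5ccccc5)cc1)[C@@H](O)[C@@H]2O[Si](C)(C)C(C)(C)C | intermediate
10 | (2R,4R)-7,8-bis(benzyloxy)-2-[4-(benzyloxy)phenyl]-4-(tert-butyldimethylsilyloxy)chroman-3-one (2α-aryl, 4α-silyloxy) | c1cc2c(c(OCc5ccccc5)c1OCc5ccccc5)O[C@H](c1ccc(OCc5ccccc5)cc1)C(=O)[C@@H]2O[Si](C)(C)C(C)(C)C | intermediate
11 | 7,8-bis(benzyloxy)-2α-[4-(benzyloxy)phenyl]-4α-(tert-butyldimethylsilyloxy)chroman-3α-ol (all-cis) | c1cc2c(c(OCc5ccccc5)c1OCc5ccccc5)O[C@H](c1ccc(OCc5ccccc5)cc1)[C@H](O)[C@@H]2O[Si](C)(C)C(C)(C)C | intermediate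
12 | (2R,3R,4R)-7,8-bis(benzyloxy)-2-[4-(benzyloxy)phenyl]chroman-3,4-diol (tri-O-benzyl-epioritin-4α-ol) | c1cc2c(c(OCc5ccccc5)c1OCc5ccccc5)O[C@H](c1ccc(OCc5ccccc5)cc1)[C@H](O)[C@@H]2O | intermediate
13 | 3,4-O-isopropylidene ketal of 12 (cis-fused) | c1cc2c(c(OCc5ccccc5)c1OCc5ccccc5)O[C@H](c1ccc(OCc5ccccc5)cc1)[C@H](O3)[C@@H]2OC3(C)C | intermediate
14 | 3α,4α-di-O-acetate of 12 | c1cc2c(c(OCc5ccccc5)c1OCc5ccccc5)O[C@H](c1ccc(OCc5ccccc5)cc1)[C@H](OC(C)=O)[C@@H]2OC(C)=O | intermediate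
15 | 6-bromo-3α,4α-di-O-acetate of 12 | Brc1cc2c(c(OCc5ccccc5)c1OCc5ccccc5)O[C@H](c1ccc(OCc5ccccc5)cc1)[C@H](OC(C)=O)[C@@H]2OC(C)=O | intermediate
16 | 6-bromo-3-O-acetyl-tri-O-benzyl-epioritin-(4β→6)-tri-O-benzyl-epioritin-4α-ol 3,4-acetonide | Brc1cc2c(c(OCc5ccccc5)c1OCc5ccccc5)O[C@H](c1ccc(OCc5ccccc5)cc1)[C@H](OC(C)=O)[C@H]2c1cc2c(c(OCc5ccccc5)c1OCc5ccccc5)O[C@H](c1ccc(OCc5ccccc5)cc1)[C@H](O3)[C@@H]2OC3(C)C | intermediate
17 | 6-bromo-tri-O-benzyl-epioritin-(4β→6)-tri-O-benzyl-epioritin-4α-ol 3,4-acetonide (upper 3α-OH free) | Brc1cc2c(c(OCc5ccccc5)c1OCc5ccccc5)O[C@H](c1ccc(OCc5ccccc5)cc1)[C@H](O)[C@H]2c1cc2c(c(OCc5ccccc5)c1OCc5ccccc5)O[C@H](c1ccc(OCc5ccccc5)cc1)[C@H](O3)[C@@H]2OC3(C)C | intermediate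
18 | 6-bromo-tetra-O-benzyl-epioritin-(4β→6)-tri-O-benzyl-epioritin-4α-ol 3,4-acetonide (dimer bromide) | Brc1cc2c(c(OCc5ccccc5)c1OCc5ccccc5)O[C@H](c1ccc(OCc5ccccc5)cc1)[C@H](OCc5ccccc5)[C@H]2c1cc2c(c(OCc5ccccc5)c1OCc5ccccc5)O[C@H](c1ccc(OCc5ccccc5)cc1)[C@H](O3)[C@@H]2OC3(C)C | intermediate
19 | 2,3,4-trihydroxybenzaldehyde | O=Cc1ccc(O)c(O)c1O | starting material
20 | 3,4-bis(benzyloxy)-2-hydroxybenzaldehyde | O=Cc1ccc(OCc2ccccc2)c(OCc2ccccc2)c1O | intermediate
21 | 6-lithio derivative of the dimer (aryllithium, not isolated) | [Li]c1cc2c(c(OCc5ccccc5)c1OCc5ccccc5)O[C@H](c1ccc(OCc5ccccc5)cc1)[C@H](OCc5ccccc5)[C@H]2c1cc2c(c(OCc5ccccc5)c1OCc5ccccc5)O[C@H](c1ccc(OCc5ccccc5)cc1)[C@H](O3)[C@@H]2OC3(C)C | intermediate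
22 | [3,4-bis(benzyloxy)-2-hydroxyphenyl](dimer-6-yl)methanol (benzhydrol, both carbinol epimers, not isolated) | OC(c1ccc(OCc5ccccc5)c(OCc5ccccc5)c1O)c1cc2c(c(OCc5ccccc5)c1OCc5ccccc5)O[C@H](c1ccc(OCc5ccccc5)cc1)[C@H](OCc5ccccc5)[C@H]2c1cc2c(c(OCc5ccccc5)c1OCc5ccccc5)O[C@H](c1ccc(OCc5ccccc5)cc1)[C@H](O3)[C@@H]2OC3(C)C | intermediate
23 | 5,6-bis(benzyloxy)-2-[(dimer-6-yl)(p-tolylsulfonyl)methyl]phenol (both epimers at the sulfonyl carbon) | Cc1ccc(cc1)S(=O)(=O)C(c1ccc(OCc5ccccc5)c(OCc5ccccc5)c1O)c1cc2c(c(OCc5ccccc5)c1OCc5ccccc5)O[C@H](c1ccc(OCc5ccccc5)cc1)[C@H](OCc5ccccc5)[C@H]2c1cc2c(c(OCc5ccccc5)c1OCc5ccccc5)O[C@H](c1ccc(OCc5ccccc5)cc1)[C@H](O3)[C@@H]2OC3(C)C | intermediate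
24 | 2-bromo-4'-hydroxyacetophenone | O=C(CBr)c1ccc(O)cc1 | starting material
25 | 4-(bromoacetyl)phenyl trifluoromethanesulfonate | O=C(CBr)c1ccc(OS(=O)(=O)C(F)(F)F)cc1 | intermediate
26 | quinine or quinidine (configuration not encoded in the SMILES of 26, 27 and 29) | COc1ccc2nccc(C(C3CC4CCN3CC4C=C)O)c2c1 | starting material
27 | N-[2-oxo-2-(4-trifluoromethanesulfonyloxyphenyl)ethyl]quininium or -quinidinium bromide | [Br-].COc1ccc2nccc(C(C3CC4CC[N+]3(CC(=O)c5ccc(OS(=O)(=O)C(F)(F)F)cc5)CC4C=C)O)c2c1 | intermediate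
28 | 2,3-bis(benzyloxy)-6-[(dimer-6-yl)methylidene]cyclohexa-2,4-dien-1-one (ortho-quinone methide, not isolated) | O=C1C(OCc5ccccc5)=C(OCc5ccccc5)C=CC1=Cc1cc2c(c(OCc5ccccc5)c1OCc5ccccc5)O[C@H](c1ccc(OCc5ccccc5)cc1)[C@H](OCc5ccccc5)[C@H]2c1cc2c(c(OCc5ccccc5)c1OCc5ccccc5)O[C@H](c1ccc(OCc5ccccc5)cc1)[C@H](O3)[C@@H]2OC3(C)C | intermediate
29 | ammonium ylide from 27 (not isolated) | COc1ccc2nccc(C(C3CC4CC[N+]3([CH-]C(=O)c5ccc(OS(=O)(=O)C(F)(F)F)cc5)CC4C=C)O)c2c1 | intermediate
30 | trans-(2S,3R)-6,7-bis(benzyloxy)-3-(dimer-6-yl)-2-[4-(trifluoromethanesulfonyloxy)benzoyl]-2,3-dihydrobenzofuran | FC(F)(F)S(=O)(=O)Oc1ccc(C(=O)[C@H]2Oc3c(ccc(OCc5ccccc5)c3OCc5ccccc5)[C@@H]2c3cc4c(c(OCc5ccccc5)c3OCc5ccccc5)O[C@H](c3ccc(OCc5ccccc5)cc3)[C@H](OCc5ccccc5)[C@H]4c3cc4c(c(OCc5ccccc5)c3OCc5ccccc5)O[C@H](c3ccc(OCc5ccccc5)cc3)[C@H](O6)[C@@H]4OC6(C)C)cc1 | intermediate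
31 | (S)-carbinol of 30, (S)-[(2S,3R)-dihydrobenzofuran-2-yl][4-(trifluoromethanesulfonyloxy)phenyl]methanol | FC(F)(F)S(=O)(=O)Oc1ccc([C@H](O)[C@H]2Oc3c(ccc(OCc5ccccc5)c3OCc5ccccc5)[C@@H]2c3cc4c(c(OCc5ccccc5)c3OCc5ccccc5)O[C@H](c3ccc(OCc5ccccc5)cc3)[C@H](OCc5ccccc5)[C@H]4c3cc4c(c(OCc5ccccc5)c3OCc5ccccc5)O[C@H](c3ccc(OCc5ccccc5)cc3)[C@H](O6)[C@@H]4OC6(C)C)cc1 | intermediate
32 | (S)-mesylate of 31, trans-3-aryl-2-[α-mesyloxy-4-(triflyloxy)benzyl]-6,7-bis(benzyloxy)-2,3-dihydrobenzofuran on the protected dimer (key-step precursor) | FC(F)(F)S(=O)(=O)Oc1ccc([C@H](OS(C)(=O)=O)[C@H]2Oc3c(ccc(OCc5ccccc5)c3OCc5ccccc5)[C@@H]2c3cc4c(c(OCc5ccccc5)c3OCc5ccccc5)O[C@H](c3ccc(OCc5ccccc5)cc3)[C@H](OCc5ccccc5)[C@H]4c3cc4c(c(OCc5ccccc5)c3OCc5ccccc5)O[C@H](c3ccc(OCc5ccccc5)cc3)[C@H](O6)[C@@H]4OC6(C)C)cc1 | intermediate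
33 | aryl-bridged oxiranium (oxonium) methanesulfonate, O+ bonded to C8a, C2 and C3 (not isolated) | FC(F)(F)S(=O)(=O)Oc1ccc([C@H]2[O+]3c4c(OCc5ccccc5)c(OCc5ccccc5)ccc4[C@H](c6cc7c(c(OCc5ccccc5)c6OCc5ccccc5)O[C@H](c6ccc(OCc5ccccc5)cc6)[C@H](OCc5ccccc5)[C@H]7c6cc7c(c(OCc5ccccc5)c6OCc5ccccc5)O[C@H](c6ccc(OCc5ccccc5)cc6)[C@H](O8)[C@@H]7OC8(C)C)[C@@H]23)cc1.CS(=O)(=O)[O-] | intermediate
34 | protected trimer, top unit 2α-aryl-3α-acetoxy-4β-aryl with 4'-O-triflate (key-step product) | FC(F)(F)S(=O)(=O)Oc1ccc([C@H]2Oc3c(ccc(OCc5ccccc5)c3OCc5ccccc5)[C@H](c3cc4c(c(OCc5ccccc5)c3OCc5ccccc5)O[C@H](c3ccc(OCc5ccccc5)cc3)[C@H](OCc5ccccc5)[C@H]4c3cc4c(c(OCc5ccccc5)c3OCc5ccccc5)O[C@H](c3ccc(OCc5ccccc5)cc3)[C@H](O6)[C@@H]4OC6(C)C)[C@H]2OC(C)=O)cc1 | intermediate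
35 | trimer with lower 3α,4α-diol free (top 3-acetate, 4'-triflate) | FC(F)(F)S(=O)(=O)Oc1ccc([C@H]2Oc3c(ccc(OCc5ccccc5)c3OCc5ccccc5)[C@H](c3cc4c(c(OCc5ccccc5)c3OCc5ccccc5)O[C@H](c3ccc(OCc5ccccc5)cc3)[C@H](OCc5ccccc5)[C@H]4c3cc4c(c(OCc5ccccc5)c3OCc5ccccc5)O[C@H](c3ccc(OCc5ccccc5)cc3)[C@H](O)[C@@H]4O)[C@H]2OC(C)=O)cc1 | intermediate
36 | nona-O-benzyl trimer (top 3-OH and 4'-OH, lower 3,4-diol free) | Oc1ccc([C@H]2Oc3c(ccc(OCc5ccccc5)c3OCc5ccccc5)[C@H](c3cc4c(c(OCc5ccccc5)c3OCc5ccccc5)O[C@H](c3ccc(OCc5ccccc5)cc3)[C@H](OCc5ccccc5)[C@H]4c3cc4c(c(OCc5ccccc5)c3OCc5ccccc5)O[C@H](c3ccc(OCc5ccccc5)cc3)[C@H](O)[C@@H]4O)[C@H]2O)cc1 | intermediate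
37 | epioritin-(4β→6)-epioritin-(4β→6)-epioritin-4α-ol | Oc1ccc([C@H]2Oc3c(ccc(O)c3O)[C@H](c3cc4c(c(O)c3O)O[C@H](c3ccc(O)cc3)[C@H](O)[C@H]4c3cc4c(c(O)c3O)O[C@H](c3ccc(O)cc3)[C@H](O)[C@@H]4O)[C@H]2O)cc1 | target

**Count**

Total step count: 25. Longest linear sequence: 21 steps (1–8, 10–14, 16, 19–25).

**Steps most likely to fail**

1. Step 22 (ring expansion). The benzylic mesylate may ionise before the ring oxygen can attack from the rear, which loses the C2 configuration; acetate may open the bridged ion at the benzylic carbon and return a dihydrobenzofuran acetate; or elimination to the enol ether may compete. The fallback attaches the top unit as a preformed 2,3-cis unit by the known Lewis acid coupling of a flavan-4-yl acetate, setting out from 18 and 15. Bromide 18 is debrominated (n-BuLi, THF, −78 °C, then MeOH) to tetra-O-benzyl-epioritin-(4β→6)-tri-O-benzyl-epioritin-4α-ol acetonide F1. Its free C6 is coupled with bromo diacetate 15 (BF3·OEt2, CH2Cl2, −78 °C) to give the 6-bromo-3-O-acetyl trimer F2, with the top unit 4β-linked for the same reason as in step 12. K2CO3 in MeOH gives the 3-hydroxy trimer F3, aqueous acetic acid gives the trimer diol F4, and hydrogenolysis over Pd(OH)2/C with Et3N removes the ten benzyl groups and the bromine, coming back to the route at 37.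

2. Step 19 ([4+1] annulation). The chiral leaving group may discriminate poorly between the faces of this hindered quinone methide, or the betaine may close before it equilibrates, giving mixtures at C2 and C3 of the dihydrobenzofuran. The fallback gives up reagent control and relies on separation, setting out from 23 and 25. Bromide 25 is alkylated with tetrahydrothiophene (acetone, rt) to the sulfonium bromide F5, whose achiral ylide (Cs2CO3, CH2Cl2) adds to the quinone methide from 23 to give both trans ketones, 30 and its (2R,3S) isomer F6. These are diastereomers because of the dimer and are separated by chromatography; the route is rejoined at 30.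

3. Step 12 (interflavan coupling). The hard Lewis acid may ionise the ketal of the nucleophile, and the pyrogallol-type A ring may attack too slowly, so that ketal loss and ether-linked or oligomeric products take over. The fallback changes the leaving group and the mode of activation, setting out from 15 and 13. Thiolysis of 15 (BnSH, BF3·OEt2, CH2Cl2, −78 °C) gives the 4β-benzylsulfanyl 3-acetate F7. It is activated with the thiophilic salt AgBF4 (THF, 0 °C) in the presence of 13, conditions that leave the ketal of the nucleophile alone, to come back at 16.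

**Further compounds**

F1 | step 22 | tetra-O-benzyl-epioritin-(4β→6)-tri-O-benzyl-epioritin-4α-ol 3,4-acetonide (debrominated dimer) | c1cc2c(c(OCc5ccccc5)c1OCc5ccccc5)O[C@H](c1ccc(OCc5ccccc5)cc1)[C@H](OCc5ccccc5)[C@H]2c1cc2c(c(OCc5ccccc5)c1OCc5ccccc5)O[C@H](c1ccc(OCc5ccccc5)cc1)[C@H](O3)[C@@H]2OC3(C)C
F2 | step 22 | 6-bromo-3-O-acetyl-tri-O-benzyl-epioritin-(4β→6)-tetra-O-benzyl-epioritin-(4β→6)-tri-O-benzyl-epioritin-4α-ol 3,4-acetonide | O(Cc5ccccc5)c1ccc([C@H]2Oc3c(cc(Br)c(OCc5ccccc5)c3OCc5ccccc5)[C@H](c3cc4c(c(OCc5ccccc5)c3OCc5ccccc5)O[C@H](c3ccc(OCc5ccccc5)cc3)[C@H](OCc5ccccc5)[C@H]4c3cc4c(c(OCc5ccccc5)c3OCc5ccccc5)O[C@H](c3ccc(OCc5ccccc5)cc3)[C@H](O6)[C@@H]4OC6(C)C)[C@H]2OC(C)=O)cc1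
F3 | step 22 | 3-hydroxy trimer from F2 (top 3α-OH free) | O(Cc5ccccc5)c1ccc([C@H]2Oc3c(cc(Br)c(OCc5ccccc5)c3OCc5ccccc5)[C@H](c3cc4c(c(OCc5ccccc5)c3OCc5ccccc5)O[C@H](c3ccc(OCc5ccccc5)cc3)[C@H](OCc5ccccc5)[C@H]4c3cc4c(c(OCc5ccccc5)c3OCc5ccccc5)O[C@H](c3ccc(OCc5ccccc5)cc3)[C@H](O6)[C@@H]4OC6(C)C)[C@H]2O)cc1
F4 | step 22 | trimer diol from F3 (lower 3α,4α-diol free, ten benzyl ethers, top 6-bromo) | O(Cc5ccccc5)c1ccc([C@H]2Oc3c(cc(Br)c(OCc5ccccc5)c3OCc5ccccc5)[C@H](c3cc4c(c(OCc5ccccc5)c3OCc5ccccc5)O[C@H](c3ccc(OCc5ccccc5)cc3)[C@H](OCc5ccccc5)[C@H]4c3cc4c(c(OCc5ccccc5)c3OCc5ccccc5)O[C@H](c3ccc(OCc5ccccc5)cc3)[C@H](O)[C@@H]4O)[C@H]2O)cc1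
F5 | step 19 | 1-[2-oxo-2-(4-trifluoromethanesulfonyloxyphenyl)ethyl]tetrahydrothiophenium bromide | [Br-].O=C(C[S+]1CCCC1)c1ccc(OS(=O)(=O)C(F)(F)F)cc1
F6 | step 19 | trans-(2R,3S) diastereomer of 30 | FC(F)(F)S(=O)(=O)Oc1ccc(C(=O)[C@@H]2Oc3c(ccc(OCc5ccccc5)c3OCc5ccccc5)[C@H]2c3cc4c(c(OCc5ccccc5)c3OCc5ccccc5)O[C@H](c3ccc(OCc5ccccc5)cc3)[C@H](OCc5ccccc5)[C@H]4c3cc4c(c(OCc5ccccc5)c3OCc5ccccc5)O[C@H](c3ccc(OCc5ccccc5)cc3)[C@H](O6)[C@@H]4OC6(C)C)cc1
F7 | step 12 | 3α-acetoxy-4β-(benzylsulfanyl)-6-bromo-7,8-bis(benzyloxy)-2α-[4-(benzyloxy)phenyl]chroman | Brc1cc2c(c(OCc5ccccc5)c1OCc5ccccc5)O[C@H](c1ccc(OCc5ccccc5)cc1)[C@H](OC(C)=O)[C@H]2SCc1ccccc1
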